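In each half of the target, aryl carbon C5 (ortho to the C4 hydroxyl) is joined to the quaternary cyclopentane carbon C1', which also bears a methyl group. That methyl carbon is treated as a masked O–CH2 link, so that O(C4)–CH2–C1'–C5–C4 becomes the dihydrofuran ring of a spiro 2,3-dihydrobenzofuran. A twofold enantioselective intramolecular Heck reaction of an achiral bis(aryl iodide), in which each C4 oxygen carries a (5,5-dimethylcyclopent-1-enyl)methyl group, forms both C5–C1' bonds, both dihydrofuran rings and both quaternary stereocentres in one operation. Hydrogenation, reductive scission of each O–CH2 bond and demethylation then give the bis(catechol).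

Key step: step 8

Remarks on the chemistry
- Locants: arene C1 carries the ethane bridge, C3 and C4 the oxygens, C5 the cyclopentyl group; C1' is the quaternary cyclopentane carbon and C2' the gem-dimethyl carbon. Spiro compounds 11–13 use benzofuran locants (C3 there is C1' of the target).
- Structure check: 10 and 12 map atom for atom onto 17, and neither needs correction. The spiro centres of 11–13 are (R). The same spatial arrangement is (S) in 14–17 only because the O–CH2 branch (highest rank) becomes CH3 (lowest rank); no centre is inverted.
- Assumption: (R)-BINAP is taken to give the (R,R) product under silver conditions. The sense is to be confirmed on a one-ring model ether; if it is reversed, (S)-BINAP is used with nothing else changed.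
- Protecting groups: the C3 oxygen stays a methyl ether from the vanillin core to the last step. The C4 oxygen is benzyl-protected only for the carbonyl coupling (commercial O-benzylvanillin) and is freed in the operation that saturates the stilbene, so this costs no step.
- The precursor skeleton is kept as it is: iodide and methoxy block both positions ortho to the tether oxygen and the para position carries the bridge, so the allyl aryl ether has no free site for rearrangement or C-alkylation.

Step 1
Reactants: 1 4-(benzyloxy)-3-methoxybenzaldehyde (two molecules)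
Product: 2 (E)-1,2-bis[4-(benzyloxy)-3-methoxyphenyl]ethene
Conditions: TiCl4, Zn, THF, reflux
Reagents that add atoms: none
Why: McMurry coupling, in which low-valent titanium joins two aldehyde carbons as a titanium pinacolate and deoxygenates it to the stilbene; the benzyl ether keeps the phenol from consuming the titanium reagent, and alkene geometry is irrelevant because the double bond is hydrogenated next.

Step 2
Reactants: 2 (E)-1,2-bis[4-(benzyloxy)-3-methoxyphenyl]ethene
Product: 3 4,4'-(ethane-1,2-diyl)bis(2-methoxyphenol)
Conditions: H2 (1 atm), Pd/C, THF–MeOH, rt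
Reagents that add atoms: none
Why: Heterogeneous catalytic hydrogenation should saturate the stilbene C=C and hydrogenolyse both benzyl ethers in the same operation, while the methyl ethers and the unactivated ArCH2–CH2Ar bond are inert.

Step 3
Reactants: 3 4,4'-(ethane-1,2-diyl)bis(2-methoxyphenol)
Product: 4 4,4'-(ethane-1,2-diyl)bis(2-iodo-6-methoxyphenol)
Conditions: I2 (2.1 equiv), NaHCO3, THF–H2O, 0 °C to rt
Reagents that add atoms: iodine, II
Why: Electrophilic aromatic iodination of the phenoxide: the para position holds the bridge and one ortho position holds OMe, so iodine should enter the remaining ortho carbon (C5) of each ring, and one equivalent of iodine per ring limits further iodination.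

Step 4
Reactants: 5 2,2-dimethylcyclopentanone
Product: 6 N'-[(1E)-2,2-dimethylcyclopentylidene]-2,4,6-tri(propan-2-yl)benzenesulfonohydrazide
Conditions: 2,4,6-(i-Pr)3C6H2SO2NHNH2, cat. HCl, MeOH, rt
Reagents that add atoms: 2,4,6-tri(propan-2-yl)benzenesulfonohydrazide, CC(C)c1cc(C(C)C)c(S(=O)(=O)NN)c(C(C)C)c1
Why: Acid-catalysed condensation of the ketone with the sulfonylhydrazide gives the hydrazone, with the sulfonamide nitrogen expected anti to the quaternary carbon.

Step 5
Reactants: 6 N'-[(1E)-2,2-dimethylcyclopentylidene]-2,4,6-tri(propan-2-yl)benzenesulfonohydrazide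
Product: 8 (5,5-dimethylcyclopent-1-en-1-yl)methanol, via vinyllithium 7 (not isolated)
Conditions: n-BuLi (2.2 equiv), THF, −78 to 0 °C; then (CH2O)n, −78 °C to rt; then H2O
Reagents that add atoms: formaldehyde (from paraformaldehyde), C=O
Why: Shapiro reaction: deprotonation at N–H and at the only α-CH2, then loss of sulfinate and N2, gives the vinyllithium 7 with the double bond fixed away from the gem-dimethyl carbon, and 7 adds to formaldehyde to give the primary allylic alcohol.

Step 6
Reactants: 8 (5,5-dimethylcyclopent-1-en-1-yl)methanol
Product: 9 1-(bromomethyl)-5,5-dimethylcyclopent-1-ene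
Conditions: CBr4, PPh3, CH2Cl2, 0 °C
Reagents that add atoms: carbon tetrabromide, BrC(Br)(Br)Br
Why: Appel reaction: bromide displaces the alkoxyphosphonium group at the primary carbon under neutral conditions, which avoids acid-promoted allylic transposition.

Step 7
Reactants: 4 4,4'-(ethane-1,2-diyl)bis(2-iodo-6-methoxyphenol); 9 1-(bromomethyl)-5,5-dimethylcyclopent-1-ene (2.4 equiv)
Product: 10 1,2-bis{4-[(5,5-dimethylcyclopent-1-en-1-yl)methoxy]-3-iodo-5-methoxyphenyl}ethane
Conditions: K2CO3, DMF, rt to 50 °C
Reagents that add atoms: none
Why: Williamson ether synthesis: each phenoxide displaces the primary allylic bromide by SN2; C-alkylation is excluded because both ortho positions and the para position are substituted, and attack at the ring CH (SN2′) is sterically less favourable than attack at CH2.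

Step 8
Reactants: 10 1,2-bis{4-[(5,5-dimethylcyclopent-1-en-1-yl)methoxy]-3-iodo-5-methoxyphenyl}ethane
Product: 12 1,2-bis[(3R)-7-methoxy-5',5'-dimethyl-2H-spiro[1-benzofuran-3,1'-cyclopent-2'-en]-5-yl]ethane, via mono-cyclised aryl iodide 11 (not isolated)
Conditions: Pd(OAc)2 (20 mol%), (R)-BINAP (45 mol%), Ag3PO4 (2 equiv), DMA, 80 °C
Reagents that add atoms: none
Why: BINAP reduces Pd(OAc)2 to a zerovalent palladium–BINAP complex that inserts into each Ar–I bond; Ag3PO4 removes iodide, so the cationic arylpalladium keeps both phosphorus atoms bound while the tethered alkene coordinates, and syn migratory insertion followed by syn β-hydride elimination releases the cyclopentene and a palladium hydride that the phosphate base returns to zerovalent palladium. The closest known reaction type is the enantioselective intramolecular Heck cyclisation of aryl iodides onto trisubstituted cycloalkenes under silver-promoted (cationic) conditions, which builds spiro quaternary carbons. Each dihydrofuran ring closes in the 5-exo-trig mode, the aryl carbon bonding to the fully substituted alkene carbon. Each spiro centre (C3 of the benzofuran, C1' of the target) is set by the chiral bisphosphine, which selects the enantiotopic alkene face at each end independently because the two sites are separated by the ethane bridge. The step needs exo regioselectivity (enforced by the three-atom O–CH2 tether), one direction of β-hydride elimination (the spiro carbon has no hydrogen, so elimination goes toward C3', and later alkene migration is harmless because the ring is hydrogenated) and Ar–I insertion ahead of ionisation of the allyl aryl ether (the iodide is the faster site). Because two independent events are combined, most minor-sense cyclisation should end in the separable meso diastereomer, which should raise the enantiomeric purity of the C2-symmetric product above that of a single event.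

Step 9
Reactants: 12 1,2-bis[(3R)-7-methoxy-5',5'-dimethyl-2H-spiro[1-benzofuran-3,1'-cyclopent-2'-en]-5-yl]ethane
Product: 13 1,2-bis[(3R)-7-methoxy-2',2'-dimethyl-2H-spiro[1-benzofuran-3,1'-cyclopentan]-5-yl]ethane
Conditions: H2 (1–3 atm), Pd/C, EtOAc, rt
Reagents that add atoms: none
Why: Catalytic hydrogenation of the cis-disubstituted cyclopentene; both alkene carbons become CH2, so no stereocentre is created, the spiro centre is untouched, and an alkyl aryl ether without a benzylic C–O bond is not hydrogenolysed.

Step 10
Reactants: 13 1,2-bis[(3R)-7-methoxy-2',2'-dimethyl-2H-spiro[1-benzofuran-3,1'-cyclopentan]-5-yl]ethane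
Product: 15 4,4'-(ethane-1,2-diyl)bis{2-methoxy-6-[(1S)-1,2,2-trimethylcyclopentyl]phenol}, via tetralithiated ring-opened intermediate 14 (not isolated)
Conditions: lithium 4,4'-di-tert-butylbiphenylide (LiDBB, excess), THF, 0 °C; then H2O
Reagents that add atoms: none
Why: Reductive ring opening of a 2,3-dihydrobenzofuran by an arene radical anion: electron transfer into the alkoxyarene is followed by scission of the O–CH2 bond to a lithium phenoxide and a primary radical, a second electron gives the alkyllithium of 14, and protonation gives the C1' methyl group; no bond to C1' is broken, so its configuration is retained.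

Step 11
Reactants: 15 4,4'-(ethane-1,2-diyl)bis{2-methoxy-6-[(1S)-1,2,2-trimethylcyclopentyl]phenol}
Product: 17 5,5'-(ethane-1,2-diyl)bis{3-[(1S)-1,2,2-trimethylcyclopentyl]benzene-1,2-diol}, via bis(bromobenzodioxaborole) 16 (not isolated)
Conditions: BBr3, CH2Cl2, −78 to 0 °C; then H2O
Reagents that add atoms: none
Why: Lewis-acid demethylation: BBr3 borylates the phenol and coordinates the neighbouring methoxy oxygen, bromide attacks the methyl carbon by SN2, and hydrolysis of the cyclic bromoborate 16 frees the catechol; the low temperature guards against acid-induced loss of the tertiary cyclopentyl group.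

Compound list
1 | 4-(benzyloxy)-3-methoxybenzaldehyde (O-benzylvanillin) | COc1cc(C=O)ccc1OCc1ccccc1 | starting material
2 | (E)-1,2-bis[4-(benzyloxy)-3-methoxyphenyl]ethene | COc1cc(/C=C/c2ccc(OCc3ccccc3)c(OC)c2)ccc1OCc1ccccc1 | intermediate
3 | 4,4'-(ethane-1,2-diyl)bis(2-methoxyphenol) | COc1cc(CCc2ccc(O)c(OC)c2)ccc1O | intermediate
4 | 4,4'-(ethane-1,2-diyl)bis(2-iodo-6-methoxyphenol) | COc1cc(CCc2cc(I)c(O)c(OC)c2)cc(I)c1O | intermediate
5 | 2,2-dimethylcyclopentanone | CC1(C)CCCC1=O | starting material
6 | N'-[(1E)-2,2-dimethylcyclopentylidene]-2,4,6-tri(propan-2-yl)benzenesulfonohydrazide | CC(C)c1cc(C(C)C)c(S(=O)(=O)N/N=C2\CCCC2(C)C)c(C(C)C)c1 | intermediate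
7 | (5,5-dimethylcyclopent-1-en-1-yl)lithium | [Li]C1=CCCC1(C)C | intermediate (not isolated)
8 | (5,5-dimethylcyclopent-1-en-1-yl)methanol | OCC1=CCCC1(C)C | intermediate
9 | 1-(bromomethyl)-5,5-dimethylcyclopent-1-ene | BrCC1=CCCC1(C)C | intermediate
10 | 1,2-bis{4-[(5,5-dimethylcyclopent-1-en-1-yl)methoxy]-3-iodo-5-methoxyphenyl}ethane (achiral Heck precursor) | C(Cc1cc(OC)c(OCC2=CCCC2(C)C)c(I)c1)c1cc(OC)c(OCC2=CCCC2(C)C)c(I)c1 | intermediate
11 | (3R)-5-(2-{4-[(5,5-dimethylcyclopent-1-en-1-yl)methoxy]-3-iodo-5-methoxyphenyl}ethyl)-7-methoxy-5',5'-dimethyl-2H-spiro[1-benzofuran-3,1'-cyclopent-2'-ene] | COc1cc(CCc2cc(OC)c3OC[C@@]4(C=CCC4(C)C)c3c2)cc(I)c1OCC1=CCCC1(C)C | intermediate (not isolated)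
12 | 1,2-bis[(3R)-7-methoxy-5',5'-dimethyl-2H-spiro[1-benzofuran-3,1'-cyclopent-2'-en]-5-yl]ethane | C(Cc1cc(OC)c2OC[C@@]3(C=CCC3(C)C)c2c1)c1cc(OC)c2OC[C@@]3(C=CCC3(C)C)c2c1 | intermediate
13 | 1,2-bis[(3R)-7-methoxy-2',2'-dimethyl-2H-spiro[1-benzofuran-3,1'-cyclopentan]-5-yl]ethane | C(Cc1cc(OC)c2OC[C@@]3(CCCC3(C)C)c2c1)c1cc(OC)c2OC[C@@]3(CCCC3(C)C)c2c1 | intermediate
14 | dilithium 4,4'-(ethane-1,2-diyl)bis{2-methoxy-6-[(1S)-1-(lithiomethyl)-2,2-dimethylcyclopentyl]phenolate} | [Li]C[C@@]1(CCCC1(C)C)c1cc(CCc2cc(OC)c(O[Li])c([C@@]3(C[Li])CCCC3(C)C)c2)cc(OC)c1O[Li] | intermediate (not isolated)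
15 | 4,4'-(ethane-1,2-diyl)bis{2-methoxy-6-[(1S)-1,2,2-trimethylcyclopentyl]phenol} | C(Cc1cc(OC)c(O)c([C@@]2(C)CCCC2(C)C)c1)c1cc(OC)c(O)c([C@@]2(C)CCCC2(C)C)c1 | intermediate
16 | 1,2-bis{2-bromo-7-[(1S)-1,2,2-trimethylcyclopentyl]-1,3,2-benzodioxaborol-5-yl}ethane | BrB1Oc2cc(CCc3cc4OB(Br)Oc4c(c3)[C@@]3(C)CCCC3(C)C)cc(c2O1)[C@@]1(C)CCCC1(C)C | intermediate (not isolated)
17 | 5,5'-(ethane-1,2-diyl)bis{3-[(1S)-1,2,2-trimethylcyclopentyl]benzene-1,2-diol} (CNP0144189.1) | CC1(C)CCC[C@]1(C)c1cc(CCc2cc(O)c(O)c([C@@]3(C)CCCC3(C)C)c2)cc(O)c1O | target

Total step count: 11.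
Longest linear sequence: 8 steps (1 → 2 → 3 → 4 → 10 → 12 → 13 → 15 → 17; the branch from 5 through 6, 8 and 9 is equally long).

Steps most likely to fail

Step 8. The chiral catalyst may discriminate poorly between the two faces of the hindered trisubstituted alkene at one or both ends. This would show as a large share of the meso diastereomer and low enantiomeric purity of the C2-symmetric isomer. The fallback gives up catalyst control and separates instead. It sets out from 10: cyclisation with the achiral system Pd(OAc)2/PPh3/Ag2CO3 in MeCN at 80 °C should give the stereo-random bis-spirocycle F1 (racemate plus meso form). The meso diastereomer is removed on silica or by crystallisation. The racemate is resolved by preparative chromatography on a cellulose tris(3,5-dimethylphenylcarbamate) phase, and the (R,R) enantiomer comes back to the route as 12.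

Step 10. Electron transfer may cut the O–CH3 bond first and leave a lithium phenoxide whose ring no longer accepts an electron, so that the dihydrofuran survives. A 1,2-aryl shift of the intermediate primary radical is a second loss channel. The fallback replaces one-electron by two-electron chemistry and sets out from 13. Reduction with excess Et3SiH and catalytic B(C6F5)3 in CH2Cl2 silylates each ether oxygen and delivers hydride to the attached carbon, so that the ring O–CH2 becomes CH3 and the O-methyl group leaves as methane. This should give the tetrakis(triethylsilyl) ether of the target F2, which HCl in MeOH desilylates. The fallback comes back to the route at 17 and makes step 11 unnecessary. Its own weak point is hydride delivery at a neopentyl-type carbon.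

Step 5. The vinyllithium 7 may be protonated (by solvent or by incompletely depolymerised paraformaldehyde) faster than it adds to formaldehyde, which would return 3,3-dimethylcyclopentene. The fallback replaces the organolithium by a palladium carbonylation and sets out from 5. LiN(i-Pr)2 and then PhNTf2 in THF at −78 °C give the enol triflate 5,5-dimethylcyclopent-1-en-1-yl trifluoromethanesulfonate F3 (only C5 can be deprotonated). Methoxycarbonylation with Pd(OAc)2, PPh3, CO, MeOH and Et3N in DMF gives methyl 5,5-dimethylcyclopent-1-ene-1-carboxylate F4. Reduction with i-Bu2AlH in CH2Cl2 at −78 °C comes back to the route at 8.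

Further compounds
F1 | step 8 | 1,2-bis[7-methoxy-5',5'-dimethyl-2H-spiro[1-benzofuran-3,1'-cyclopent-2'-en]-5-yl]ethane, racemate plus meso form | C(Cc1cc(OC)c2OCC3(C=CCC3(C)C)c2c1)c1cc(OC)c2OCC3(C=CCC3(C)C)c2c1
F2 | step 10 | tetrakis(triethylsilyl) ether of 17 | CC[Si](CC)(CC)Oc1cc(CCc2cc(O[Si](CC)(CC)CC)c(O[Si](CC)(CC)CC)c([C@@]3(C)CCCC3(C)C)c2)cc([C@@]2(C)CCCC2(C)C)c1O[Si](CC)(CC)CC
F3 | step 5 | 5,5-dimethylcyclopent-1-en-1-yl trifluoromethanesulfonate | CC1(C)CCC=C1OS(=O)(=O)C(F)(F)F
F4 | step 5 | methyl 5,5-dimethylcyclopent-1-ene-1-carboxylate | COC(=O)C1=CCCC1(C)C
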